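At early times the reagent stood as X in the second phase and reached the reaction phase as E by transfer.

G 1.0 mM; X 3.00 mM; time 1.5 min; volume of the second phase over the first 0.25

    E ⇌ X, rate k1*([E] - [X]/K1) per volume of the first phase (K1 = 0.75, k1 = 0.17 s⁻¹)
    G + E → G.E (k2 = 64 L mol⁻¹ s⁻¹)
    E ⇌ Z (K3 = 11, k3 = 0.0075 s⁻¹)
    2 E → E2 (k4 = 42 L mol⁻¹ s⁻¹)

- G.E at 1.5 min, in percent of the G charged
- the change that raises the amount of G.E at 1.5 min, in percent of the G charged most ("none" if none brings more than 2 percentage points) (blue / green / none)
- amount of G.E at 1.5 min, in percent of the G charged, after blue

- where a step has two of a species, its rate is k times that concentration squared, and two are used at each turn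
- in the second phase: X; everything else is in the first
- charges count per volume of the first phase; a concentration in a rate is the amount of a species over the volume of its own phase; every rate counts per litre of the first phase
- run time (flask): 1.5 min

1. Transfer. The two phases relaxed in 0.929 s, far shorter than the 0.18 min half-life of E by coupling with G as charged. I therefore kept the phases balanced, with a share f = 0.842 of the E and X together present as E.

2. Price. I carried S, twice the dimerisation constant times f over the coupling constant, a selectivity factor: 1.11. Multiplied by the reagent in E and X over G, it gave the rate of E's loss to E2 over the rate of its loss to G.E.

3. Rule. I let dimerisation carry the fall of E. With P the reagent left for that fall and T twice the dimerisation constant times f squared times P times time, the fraction of G left is (1 + T) to the power −1/S.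

4. Ledger, per litre of the first phase. From 3.00 mM charged, I first booked 1.0 mM to G whole, leaving the unreacted G as the correction. I then booked 0.234 mM to Z, forward step only, for G falling by a factor of about e squared. That left P = 1.77 mM.

5. Correction. T came to 9.47, so I reckoned G left at 11.9% and G.E at 88.1%.

6. Closing. That left 1.89 mM of reagent outside G.E and Z. My rule kept 0.169 mM of it unspent as E and X, and I booked the other 1.72 mM of reagent to E2 by subtraction, more than I booked to coupling.

7. Changes. With the same entries I reckoned that blue left 5.15% of G and gave 94.9%. Green shortened a relaxation already brief beside the run, so I chose blue.

The forecast gave 83%, blue and 92%, holding that “only more X raises the yield appreciably”.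

The simulation gave 84.5%, with blue reaching 93.5%, a gain of 9 percentage points, while green moved the yield by −0.74 points.

I used S on the same flask read at 50 s. T scaled with time to 5.26, so I reckoned G left at 19.0% and G.E at 81.0%. That flask stood at 80.3%, with 0.143 mM of E. From that reading to 1.50 min, my reckoning added 7.1 points of G.E, and the flask added 4.2 points.

(The numbers of this flask were drawn at random within sensible limits; what happens was integrated by code.)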